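**Strategy.** Everything rests on cutting the C2–C3 bond of pyranone ring C. Seen this way, C2 with ring B is just the methylene of a 4-(benzyloxy)benzyl ether on O1, and C3–C4 is an acetyl group on ring A. The key step exploits that this O1–C2 methylene is benzylic, ether-activated and 1,6-related to C3. After diazo transfer to the acetyl group, a chiral divalent rhodium carboxylate makes C3 a carbene that inserts into one of the two diastereotopic C2–H bonds. One operation closes ring C, forms C2–C3 and sets C2. The 3-hydroxyl then enters trans by Rubottom oxidation. The side-chain centre comes from iridium-catalysed hydrogenation of a 1,1-diarylethene.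

Key step: step 8

Assumption: in step 6 the ligand antipode written is the one expected to give the required configuration; the antipodal ligand is equally available and would be used if a first run showed the opposite sense. In step 8 both ligand enantiomers are available, and the one that gives 2S is chosen by trial.

**Step 1**
Reactants: 1 2',6'-dihydroxy-4'-methoxyacetophenone; 2 4-(benzyloxy)benzyl chloride
Product: 3 1-[2-{[4-(benzyloxy)phenyl]methoxy}-6-hydroxy-4-methoxyphenyl]ethan-1-one
Conditions: K2CO3 (1.1 equiv), KI (cat.), acetone, reflux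
Reagents that add atoms: none
Why: Williamson etherification of a symmetric diphenol, so either hydroxyl gives the same ether, and the remaining hydroxyl is hydrogen-bonded to the acetyl group, which should stop the reaction at the mono-ether that already carries the future C2 and ring B on the future O1.

**Step 2**
Reactants: 3 the mono-ether
Product: 4 1-[6-{[4-(benzyloxy)phenyl]methoxy}-2-hydroxy-3-iodo-4-methoxyphenyl]ethan-1-one
Conditions: BnMe3N·ICl2 (1.05 equiv), NaHCO3, CH2Cl2–MeOH, rt
Reagents that add atoms: benzyltrimethylammonium dichloroiodate, C[N+](C)(C)Cc1ccccc1.Cl[I-]Cl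
Why: electrophilic aromatic iodination directed to the only open position ortho to the free phenol, which, because O1 was alkylated first, is the future C6 and not C8, the benzyl-type rings being far less activated.

**Step 3**
Reactants: 4 the iodophenol
Product: 5 1-[6-{[4-(benzyloxy)phenyl]methoxy}-3-iodo-2,4-dimethoxyphenyl]ethan-1-one
Conditions: MeI, K2CO3, DMF, 50 °C
Reagents that add atoms: iodomethane, CI
Why: Williamson methylation of the chelated phenol, methyl being chosen for the future C5 oxygen because it offers the later carbene only unactivated primary C–H bonds and is the one methyl ether that chelation-controlled cleavage removes at the end.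

**Step 4**
Reactants: 6 4'-(benzyloxy)acetophenone
Product: 7 N'-{1-[4-(benzyloxy)phenyl]ethylidene}-4-methylbenzenesulfonohydrazide
Conditions: TsNHNH2, MeOH, 60 °C
Reagents that add atoms: p-toluenesulfonyl hydrazide, Cc1ccc(S(=O)(=O)NN)cc1
Why: simple hydrazone condensation of an aryl methyl ketone, giving a crystalline carbene precursor for the next coupling.

**Step 5**
Reactants: 5 the aryl iodide; 7 the tosylhydrazone
Product: 8 1-[6-{[4-(benzyloxy)phenyl]methoxy}-3-{1-[4-(benzyloxy)phenyl]ethenyl}-2,4-dimethoxyphenyl]ethan-1-one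
Conditions: Pd2(dba)3 (2.5 mol %), XPhos (10 mol %), LiOtBu (2.4 equiv), 1,4-dioxane, 90 °C
Reagents that add atoms: none
Why: Barluenga cross-coupling, in which zerovalent palladium adds to the aryl iodide, the hydrazone-derived diazo compound gives a palladium carbene, and aryl migration followed by β-hydride elimination from the methyl group should give the 1,1-diarylethene, a reaction type that tolerates aryl halides flanked by two alkoxy groups.

**Step 6**
Reactants: 8 the 1,1-diarylethene
Product: 9 1-[6-{[4-(benzyloxy)phenyl]methoxy}-3-{(1R)-1-[4-(benzyloxy)phenyl]ethyl}-2,4-dimethoxyphenyl]ethan-1-one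
Conditions: [Ir(cod)((S)-tBu-PHOX)][B(3,5-(CF3)2C6H3)4] (2 mol %), H2 (50 bar), CH2Cl2, rt
Reagents that add atoms: none
Why: iridium N,P-ligand asymmetric hydrogenation of an unfunctionalised 1,1-diarylethene, in which the catalyst should tell the alkene faces apart because ring A, with two ortho-methoxy groups, is twisted out of the alkene plane while the 4-(benzyloxy)phenyl ring stays coplanar, so that the (R) side-chain centre is set by the ligand, with benzyl ethers and the aryl ketone inert to this homogeneous catalyst.

**Step 7**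
Reactants: 9 the (R)-diarylethane acetophenone
Product: 11 1-[6-{[4-(benzyloxy)phenyl]methoxy}-3-{(1R)-1-[4-(benzyloxy)phenyl]ethyl}-2,4-dimethoxyphenyl]-2-diazoethan-1-one, via trifluoroacetyl diketone 10 (not isolated)
Conditions: LiN(SiMe3)2, THF, −78 °C; CF3CO2CH2CF3; 5% HCl work-up; then MsN3, Et3N, H2O (1 equiv), MeCN, rt
Reagents that add atoms: 2,2,2-trifluoroethyl trifluoroacetate, O=C(OCC(F)(F)F)C(F)(F)F (trifluoroacetyl group, carried only by intermediate 10); methanesulfonyl azide, CS(=O)(=O)N=[N+]=[N-]
Why: detrifluoroacetylative diazo transfer, in which the only enolisable position, the acetyl methyl group, is activated as a trifluoroacetyl diketone and then takes up N2 from the sulfonyl azide with loss of the trifluoroacetyl group as a sulfonamide.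

**Step 8**
Reactants: 11 the diazoketone
Product: 12 (2S)-2-[4-(benzyloxy)phenyl]-6-{(1R)-1-[4-(benzyloxy)phenyl]ethyl}-5,7-dimethoxy-2,3-dihydro-4H-chromen-4-one
Conditions: Rh2(BSP)4 (dirhodium tetrakis[N-(benzenesulfonyl)prolinate], 1 mol %; ligand antipode chosen for 2S), CH2Cl2, rt, 11 added over 4 h
Reagents that add atoms: none
Why: Loss of N2 from 11 on the divalent rhodium carboxylate gives an electrophilic acyl carbene at C3, which inserts in a concerted, hydride-transfer-like three-centre step into a C–H bond of the O1–CH2 group, the positive charge building up at C2 being stabilised by the O1 lone pair and by the 4-(benzyloxy)phenyl ring. The closest known reaction type is the rhodium-carboxylate-catalysed intramolecular C–H insertion of 2-alkoxyaryl diazomethyl ketones to chroman-4-ones, including its asymmetric form with prolinate ligands. Ring C closes as a six-membered ring by 1,6 C–H insertion through a six-membered transition state in which C3, C4, C4a, C8a, O1 and C2 become the ring atoms. C2 is the only new stereocentre and is set by the chiral prolinate ligands, which select one of the two diastereotopic benzylic hydrogens, the insertion going with retention at carbon and the remote side-chain centre having no influence. The step needs site selectivity over the C–H bonds of the C5 methoxy group and chemoselectivity over carbene attack on the O1 lone pair (oxonium ylide, then 1,2-shift of the benzyl group to a benzofuran-3-one): the first is secured by the far more hydridic benzylic methylene and by the choice of methyl on the C5 oxygen, the second by the low basicity of an aryl ether oxygen conjugated to the acylated ring A, by carboxylate instead of perfluoroalkanoate ligands and by slow addition at low concentration. The side-chain methine is meta to the acyl group and cannot reach the carbene, and the two remote benzyl ether methylenes could react only through macrocyclic transition states.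

**Step 9**
Reactants: 12 the (2S)-flavanone
Product: 16 (2R,3R)-2-[4-(benzyloxy)phenyl]-6-{(1R)-1-[4-(benzyloxy)phenyl]ethyl}-3-hydroxy-5,7-dimethoxy-2,3-dihydro-4H-chromen-4-one, via TMS enol ether 13 (not isolated), via silyloxy epoxide 14 (not isolated), via 3-O-TMS ketone 15 (not isolated)
Conditions: TMSOTf, Et3N, CH2Cl2, 0 °C, dark; cold NaHCO3 wash; then DMDO, acetone–CH2Cl2, −40 °C; then 1 M HCl, THF, 0 °C
Reagents that add atoms: dimethyldioxirane, CC1(C)OO1; trimethylsilyl triflate, C[Si](C)(C)OS(=O)(=O)C(F)(F)F (silyl group, carried only by intermediates 13 to 15)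
Why: Rubottom oxidation, in which soft enolisation (no free enolate, hence no E1cB opening of ring C at C2) gives the 4-silyloxy-2H-chromene, DMDO should epoxidise it on the face anti to the C2 aryl group so that the new C3–O bond is trans to ring B (3R), and silyl migration with mild acid hydrolysis should release the α-hydroxy ketone, the sequence being kept cold and dark to avoid electrocyclic opening of the 2H-chromene.

**Step 10**
Reactants: 16 the protected dihydroflavonol
Product: 17 (2R,3R)-3,5-dihydroxy-2-(4-hydroxyphenyl)-6-[(1R)-1-(4-hydroxyphenyl)ethyl]-7-methoxy-2,3-dihydro-4H-chromen-4-one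
Conditions: BCl3 (8 equiv), C6HMe5 (6 equiv), CH2Cl2, −78 °C to 0 °C; MeOH quench
Reagents that add atoms: none
Why: Lewis-acid ether cleavage, in which BCl3 should remove both aryl benzyl ethers at low temperature with pentamethylbenzene trapping the benzyl cations, and on warming should cleave only the C5 methyl ether through its chelate with the C4 carbonyl while the non-chelated C7 methyl ether survives, C3 not being enolised under these conditions and the trans arrangement at C2/C3 being the thermodynamically favoured one.

**Compound list**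

1 | 2',6'-dihydroxy-4'-methoxyacetophenone | CC(=O)c1c(O)cc(OC)cc1O | starting material
2 | 4-(benzyloxy)benzyl chloride | ClCc1ccc(OCc2ccccc2)cc1 | starting material
3 | 1-[2-{[4-(benzyloxy)phenyl]methoxy}-6-hydroxy-4-methoxyphenyl]ethan-1-one | CC(=O)c1c(O)cc(OC)cc1OCc1ccc(OCc2ccccc2)cc1 | intermediate
4 | 1-[6-{[4-(benzyloxy)phenyl]methoxy}-2-hydroxy-3-iodo-4-methoxyphenyl]ethan-1-one | CC(=O)c1c(O)c(I)c(OC)cc1OCc1ccc(OCc2ccccc2)cc1 | intermediate
5 | 1-[6-{[4-(benzyloxy)phenyl]methoxy}-3-iodo-2,4-dimethoxyphenyl]ethan-1-one | CC(=O)c1c(OC)c(I)c(OC)cc1OCc1ccc(OCc2ccccc2)cc1 | intermediate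
6 | 4'-(benzyloxy)acetophenone | CC(=O)c1ccc(OCc2ccccc2)cc1 | starting material
7 | N'-{1-[4-(benzyloxy)phenyl]ethylidene}-4-methylbenzenesulfonohydrazide | CC(=NNS(=O)(=O)c1ccc(C)cc1)c1ccc(OCc2ccccc2)cc1 | intermediate
8 | 1-[6-{[4-(benzyloxy)phenyl]methoxy}-3-{1-[4-(benzyloxy)phenyl]ethenyl}-2,4-dimethoxyphenyl]ethan-1-one | CC(=O)c1c(OC)c(C(=C)c2ccc(OCc3ccccc3)cc2)c(OC)cc1OCc1ccc(OCc2ccccc2)cc1 | intermediate
9 | 1-[6-{[4-(benzyloxy)phenyl]methoxy}-3-{(1R)-1-[4-(benzyloxy)phenyl]ethyl}-2,4-dimethoxyphenyl]ethan-1-one | CC(=O)c1c(OC)c([C@H](C)c2ccc(OCc3ccccc3)cc2)c(OC)cc1OCc1ccc(OCc2ccccc2)cc1 | intermediate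
10 | 1-[6-{[4-(benzyloxy)phenyl]methoxy}-3-{(1R)-1-[4-(benzyloxy)phenyl]ethyl}-2,4-dimethoxyphenyl]-4,4,4-trifluorobutane-1,3-dione | O=C(CC(=O)C(F)(F)F)c1c(OC)c([C@H](C)c2ccc(OCc3ccccc3)cc2)c(OC)cc1OCc1ccc(OCc2ccccc2)cc1 | intermediate
11 | 1-[6-{[4-(benzyloxy)phenyl]methoxy}-3-{(1R)-1-[4-(benzyloxy)phenyl]ethyl}-2,4-dimethoxyphenyl]-2-diazoethan-1-one | [N-]=[N+]=CC(=O)c1c(OC)c([C@H](C)c2ccc(OCc3ccccc3)cc2)c(OC)cc1OCc1ccc(OCc2ccccc2)cc1 | intermediate
12 | (2S)-2-[4-(benzyloxy)phenyl]-6-{(1R)-1-[4-(benzyloxy)phenyl]ethyl}-5,7-dimethoxy-2,3-dihydro-4H-chromen-4-one | COc1cc2c(c(OC)c1[C@H](C)c1ccc(OCc3ccccc3)cc1)C(=O)C[C@@H](c1ccc(OCc3ccccc3)cc1)O2 | intermediate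
13 | (2S)-2-[4-(benzyloxy)phenyl]-6-{(1R)-1-[4-(benzyloxy)phenyl]ethyl}-5,7-dimethoxy-4-(trimethylsilyloxy)-2H-chromene | COc1cc2c(c(OC)c1[C@H](C)c1ccc(OCc3ccccc3)cc1)C(O[Si](C)(C)C)=C[C@@H](c1ccc(OCc3ccccc3)cc1)O2 | intermediate
14 | 3,4-epoxide of 13, oxirane oxygen on the face opposite the C2 aryl group, trimethylsilyloxy group on C4 | COc1cc2c(c(OC)c1[C@H](C)c1ccc(OCc3ccccc3)cc1)[C@]4(O[Si](C)(C)C)O[C@@H]4[C@@H](c1ccc(OCc3ccccc3)cc1)O2 | intermediate
15 | (2R,3R)-2-[4-(benzyloxy)phenyl]-6-{(1R)-1-[4-(benzyloxy)phenyl]ethyl}-5,7-dimethoxy-3-(trimethylsilyloxy)-2,3-dihydro-4H-chromen-4-one | COc1cc2c(c(OC)c1[C@H](C)c1ccc(OCc3ccccc3)cc1)C(=O)[C@H](O[Si](C)(C)C)[C@@H](c1ccc(OCc3ccccc3)cc1)O2 | intermediate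
16 | (2R,3R)-2-[4-(benzyloxy)phenyl]-6-{(1R)-1-[4-(benzyloxy)phenyl]ethyl}-3-hydroxy-5,7-dimethoxy-2,3-dihydro-4H-chromen-4-one | COc1cc2c(c(OC)c1[C@H](C)c1ccc(OCc3ccccc3)cc1)C(=O)[C@H](O)[C@@H](c1ccc(OCc3ccccc3)cc1)O2 | intermediate
17 | (2R,3R)-3,5-dihydroxy-2-(4-hydroxyphenyl)-6-[(1R)-1-(4-hydroxyphenyl)ethyl]-7-methoxy-2,3-dihydro-4H-chromen-4-one | COc1cc2c(c(O)c1[C@H](C)c1ccc(O)cc1)C(=O)[C@H](O)[C@@H](c1ccc(O)cc1)O2 | target

**Step count.** Total: 10 steps. Longest linear sequence: 9 steps (1, 2, 3, 5, 6, 7, 8, 9, 10, starting from compound 1); step 4 is a one-step side branch.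

**Steps most likely to fail**

1. Step 8. The carbene may attack the O1 lone pair instead of the C2–H bond, and the oxonium ylide would then shift the benzyl group from oxygen to carbon, giving a five-membered benzofuranone. Alternatively, the catalyst may discriminate poorly between the two diastereotopic benzylic hydrogens. The fallback avoids a carbene altogether while closing the same C2–C3 bond. It sets out from diazoketone 11, which is oxidised with dimethyldioxirane (acetone, 0 °C) to the aryl glyoxal F1. Irradiation of F1 with visible light (above 400 nm, dry benzene, rt) should trigger a Norrish–Yang photocyclisation: the excited 1,2-dicarbonyl abstracts a benzylic hydrogen of the O1–CH2 group through its aldehyde oxygen, and the resulting 1,6-biradical closes C2–C3 with the hydroxyl already on C3. The route is rejoined at 16, bypassing steps 8 and 9. The price is that C2 and C3 are no longer set by a catalyst. The trans isomers (2R,3R) and (2S,3S) are diastereomers because of the fixed side-chain centre and would have to be separated by chromatography.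

2. Step 6. The alkene is flanked by a ring carrying two ortho substituents, so hydrogen uptake may be slow and facial discrimination by a purely steric catalyst may be poor. The fallback uses a directing group instead of steric discrimination. It sets out from iodophenol 4, which is coupled with hydrazone 7 under the conditions of step 5 (one further equivalent of LiOtBu) to give the free-phenol diarylethene F2. Hydrogenation of F2 with [Rh(nbd)2]BF4 and a Josiphos-type ferrocenyl bisphosphine (H2, MeOH, rt) should be directed by the ortho hydroxyl binding to rhodium, giving the (R)-diarylethane phenol F3. Methylation of F3 (MeI, K2CO3, DMF) rejoins the route at 9.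

3. Step 10. The Lewis acid may ionise the benzylic C2–O1 bond (ring opening and epimerisation at C2) or cause acid-induced loss and re-addition of the 1-arylethyl group on the electron-rich ring A, and the peri-demethylation may stall or overrun. The fallback separates the two tasks and removes the benzyl groups without any acid. It sets out from 16, which is hydrogenolysed (H2, Pd/C, EtOAc, rt) to the debenzylated dimethyl ether F4. Treatment of F4 with MgI2·OEt2 (THF–toluene, 50 °C), which cleaves only the methoxy group held in a magnesium chelate with the C4 carbonyl, arrives at 17.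

**Further compounds**

F1 | step 8 | 2-[6-{[4-(benzyloxy)phenyl]methoxy}-3-{(1R)-1-[4-(benzyloxy)phenyl]ethyl}-2,4-dimethoxyphenyl]-2-oxoacetaldehyde | O=CC(=O)c1c(OC)c([C@H](C)c2ccc(OCc3ccccc3)cc2)c(OC)cc1OCc1ccc(OCc2ccccc2)cc1
F2 | step 6 | 1-[6-{[4-(benzyloxy)phenyl]methoxy}-3-{1-[4-(benzyloxy)phenyl]ethenyl}-2-hydroxy-4-methoxyphenyl]ethan-1-one | CC(=O)c1c(O)c(C(=C)c2ccc(OCc3ccccc3)cc2)c(OC)cc1OCc1ccc(OCc2ccccc2)cc1
F3 | step 6 | 1-[6-{[4-(benzyloxy)phenyl]methoxy}-3-{(1R)-1-[4-(benzyloxy)phenyl]ethyl}-2-hydroxy-4-methoxyphenyl]ethan-1-one | CC(=O)c1c(O)c([C@H](C)c2ccc(OCc3ccccc3)cc2)c(OC)cc1OCc1ccc(OCc2ccccc2)cc1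
F4 | step 10 | (2R,3R)-3-hydroxy-2-(4-hydroxyphenyl)-6-[(1R)-1-(4-hydroxyphenyl)ethyl]-5,7-dimethoxy-2,3-dihydro-4H-chromen-4-one | COc1cc2c(c(OC)c1[C@H](C)c1ccc(O)cc1)C(=O)[C@H](O)[C@@H](c1ccc(O)cc1)O2
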